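## Retrosynthetic overview

1. The angelate goes on last, onto the 6α-hydroxyl of 2α-acetoxy-10β-benzoyloxydauc-8-ene-4β,6α-diol.
2. Ring A (five-membered) is formed second, through farnesane bond C6–C10. A C6-centred radical from a 5α,6α-epoxide closes on the isopropyl ketone. It stands in for the C6 cation, and the ketone oxygen plays the part of the captured water.
3. Ring B (seven-membered) is formed first, through farnesane bond C1–C7. A nerolidyl-type tertiary propargylic benzoate releases a (2Z)-1-benzoyloxyallyl cation, which the central C6=C7 olefin attacks through C7. A C5 silyl group steers the regiochemistry and relays the chirality.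
4. The open farnesane chain comes from 3-methylbutan-2-one, 2-methylfumaraldehyde mono-acetal, acetonylidene ylide and ethyne.
5. Ring order is B then A, across the central olefin, as in farnesyl → daucyl.

**Assumption and numbering note:** compound 2 is bought as the catalogue C5 carotenoid building block. Open-chain and ring B compounds carry farnesane numbers. Bicyclic compounds carry daucane numbers, and daucane C10, C1, C5, C4, C6, C2 correspond to farnesane C1, C7, C6, C10, C5, C8.

## Route

Step 1
Reactants: 1 3-methylbutan-2-one; 2 (E)-4,4-dimethoxy-2-methylbut-2-enal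
Product: 5 (5S,6E)-5-hydroxy-8,8-dimethoxy-2,6-dimethyloct-6-en-3-one, via enol borinate 3 (not isolated), via boron aldolate 4 (not isolated)
Conditions: (+)-Ipc2BCl, Et3N, Et2O, 0 °C; then 2, −78 → −20 °C; H2O2, MeOH, pH 7 buffer
Reagents that add atoms: none
Why: Paterson boron aldol; kinetic enolisation at the methyl group gives the diisopinocampheyl enol borinate, whose ligands (borane antipode chosen for this sense) select one aldehyde face in the cyclic transition state and set farnesane C8 as S at about 80% ee, and the minor antipode is removed later as a diastereomer once step 5 adds a catalyst-controlled centre.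

Step 2
Reactants: 5 (5S,6E)-5-hydroxy-8,8-dimethoxy-2,6-dimethyloct-6-en-3-one
Product: 6 (5S,6E)-8,8-dimethoxy-2,6-dimethyl-3-oxooct-6-en-5-yl acetate
Conditions: Ac2O, pyridine, DMAP (5 mol %), CH2Cl2, 0 °C
Reagents that add atoms: acetic anhydride, CC(=O)OC(C)=O
Why: DMAP-catalysed O-acylation installs the final acetate at once without touching the stereocentre, and the cold, weakly basic medium avoids E1cB loss from the β-acyloxy ketone.

Step 3
Reactants: 6 (5S,6E)-8,8-dimethoxy-2,6-dimethyl-3-oxooct-6-en-5-yl acetate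
Product: 7 (2E,4S)-4-acetoxy-3,7-dimethyl-6-oxooct-2-enal
Conditions: TsOH·H2O (5 mol %), acetone/H2O 10:1, rt
Reagents that add atoms: water, O
Why: Acid-catalysed acetal hydrolysis frees the conjugated aldehyde (farnesane C5); esters, ketone, olefin geometry and C8 are inert to dilute acid.

Step 4
Reactants: 7 (2E,4S)-4-acetoxy-3,7-dimethyl-6-oxooct-2-enal; 8 1-(triphenyl-λ5-phosphanylidene)propan-2-one
Product: 9 (3E,5E,7S)-7-acetoxy-6,10-dimethylundeca-3,5-diene-2,9-dione
Conditions: CH2Cl2, rt
Reagents that add atoms: none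
Why: Wittig olefination with a stabilised ylide is aldehyde-selective, essentially neutral so the γ-acetoxy enal survives, and E-selective; it adds farnesane C3, C4 and the C3 methyl.

Step 5
Reactants: 9 (3E,5E,7S)-7-acetoxy-6,10-dimethylundeca-3,5-diene-2,9-dione
Product: 10 (4R,5E,7S)-7-acetoxy-4-[dimethyl(phenyl)silyl]-6,10-dimethylundec-5-ene-2,9-dione
Conditions: PhMe2Si–Bpin, CuCl (5 mol %), trans-1-mesityl-3-(2,6-diethylphenyl)-4,5-diphenylimidazolinium BF4 (5.5 mol %, antipode giving 4R), NaOtBu (11 mol %), MeOH (2 equiv), THF, −78 → −50 °C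
Reagents that add atoms: dimethyl(phenyl)silylboronic acid pinacol ester, CC1(C)OB(OC1(C)C)[Si](C)(C)c1ccccc1
Why: Enantioselective conjugate silyl addition catalysed by an N-heterocyclic carbene complex of monovalent copper goes 1,4 because the δ-carbon is fully substituted, and the chiral ligand sets the allylsilane centre (farnesane C5) as R.

Step 6
Reactants: 10 (4R,5E,7S)-7-acetoxy-4-[dimethyl(phenyl)silyl]-6,10-dimethylundec-5-ene-2,9-dione; 11 ethynylmagnesium bromide
Product: 13 (5R,6E,8S)-8-acetoxy-5-[dimethyl(phenyl)silyl]-3,7,11-trimethyl-10-oxododec-6-en-1-yn-3-yl benzoate (both C3 epimers), via magnesium alkoxide 12 (not isolated)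
Conditions: 11 (1.05 equiv), THF, −78 °C; then BzCl, DMAP (10 mol %), −78 °C → rt
Reagents that add atoms: benzoyl chloride, O=C(Cl)c1ccccc1
Why: Grignard 1,2-addition followed by in-flask O-acylation; at −78 °C the weakly basic acetylide takes the unhindered methyl ketone ahead of the α-branched isopropyl ketone and the acetate, and the C3 epimer mixture does not matter because C3 becomes sp2 in step 7.

Step 7
Reactants: 13 (5R,6E,8S)-8-acetoxy-5-[dimethyl(phenyl)silyl]-3,7,11-trimethyl-10-oxododec-6-en-1-yn-3-yl benzoate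
Product: 16 (1S,7R)-7-[(1S)-1-acetoxy-4-methyl-3-oxopentyl]-3,7-dimethylcyclohepta-2,5-dien-1-yl benzoate, via allenyl benzoate 14 (not isolated), via gem-dibenzoate 15 (not isolated)
Conditions: AgNTf2 (5 mol %), PhCO2H (1.2 equiv), ClCH2CH2Cl, 45 °C; then Me3SiOTf (15 mol %), CH2Cl2, −78 °C, 2 mM
Reagents that add atoms: benzoic acid, O=C(O)c1ccccc1
Why: Proposed new method: monovalent silver triggers the Saucy–Marbet [3,3] shift of the tertiary propargylic benzoate to allenyl benzoate 14, benzoic acid adds to give the enal acylal 15, and Me3SiOTf ionises one benzoate to a 1-benzoyloxyallyl cation whose 2E and 2Z forms interconvert through the tertiary C3 resonance form so that only the 2Z form can close; the β-silicon effect makes the C6=C7 olefin attack C1 through C7 (seven-membered ring) instead of through C6 (six-membered ring), the only productive anti-SE2′ conformer (silyl perpendicular, C4 inside, as the cis ring olefin demands) relays 5R to 7R, and the benzoyloxy group takes the outward pseudo-equatorial site to give 1S; the closest known reaction types are the Saucy–Marbet rearrangement, the Hosomi–Sakurai allylation of acylals and allylsilane-terminated cation–olefin cyclisation.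

Step 8
Reactants: 16 (1S,7R)-7-[(1S)-1-acetoxy-4-methyl-3-oxopentyl]-3,7-dimethylcyclohepta-2,5-dien-1-yl benzoate
Product: 18 5α,6α-epoxide of 16 (1S,5S,6R,7R,8S in farnesane numbering), via side-chain dioxirane 17 (not isolated)
Conditions: KHSO5 (as 2KHSO5·KHSO4·K2SO4), NaHCO3, MeCN/aq Na2EDTA, 0 °C → rt, 5 mM
Reagents that add atoms: potassium peroxymonosulfate, [K+].[O-]S(=O)(=O)OO
Why: Ketone-directed intramolecular dioxirane epoxidation; the side-chain ketone is turned into its dioxirane and hands oxygen through a six-membered spiro transition state to the only olefin within reach (C5=C6, not the benzoate-deactivated C2=C3), and from the α face on which the side chain stands, which sets C5 and C6.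

Step 9
Reactants: 18 5α,6α-epoxide of 16
Product: 19 (1R,2S,4R,5S,6S,10S)-2-acetoxy-10-benzoyloxydauc-8-ene-4,6-diol
Conditions: Cp2TiCl2 (20 mol %), Mn, 2,4,6-collidine·HCl, THF, rt
Reagents that add atoms: none
Why: Nugent–RajanBabu/Gansäuer reductive epoxide opening followed by 5-exo radical addition to a ketone; trivalent titanium cleaves the more hindered C6–O bond, the farnesane C6 radical adds to ketone carbon C10 anti to the bulky 5α-titanoxy group (β attack, hence daucane 5α-H and the trans fusion), the isopropyl group turns toward the small H-5 so the carbinol is 4β-OH, and a second trivalent titanium traps the alkoxyl radical irreversibly.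

Step 10
Reactants: 19 (1R,2S,4R,5S,6S,10S)-2-acetoxy-10-benzoyloxydauc-8-ene-4,6-diol; 20 angelic acid
Product: 21 2α-acetoxy-6α-angeloyloxy-10β-benzoyloxydauc-8-en-4β-ol (target, CNP0248576.1)
Conditions: 20, 2,4,6-Cl3C6H2COCl, Et3N, toluene, rt; then 19, 80 °C
Reagents that add atoms: none
Why: Yamaguchi-type mixed-anhydride esterification run without DMAP keeps the Z geometry of the angelate and acylates only the secondary 6α-hydroxyl, while the tertiary 4β-hydroxyl stays free.

## Compound list

1 | 3-methylbutan-2-one | CC(C)C(C)=O | starting material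
2 | (E)-4,4-dimethoxy-2-methylbut-2-enal | COC(OC)/C=C(\C)C=O | starting material
3 | 3-methylbut-1-en-2-yl diisopinocampheylborinate | CC(C)C(=C)OB(C1CC2CC(C1C)C2(C)C)C1CC2CC(C1C)C2(C)C | intermediate
4 | diisopinocampheylboron aldolate of 5 | COC(OC)/C=C(\C)[C@@H](OB(C1CC2CC(C1C)C2(C)C)C1CC2CC(C1C)C2(C)C)CC(=O)C(C)C | intermediate
5 | (5S,6E)-5-hydroxy-8,8-dimethoxy-2,6-dimethyloct-6-en-3-one | COC(OC)/C=C(\C)[C@@H](O)CC(=O)C(C)C | intermediate
6 | (5S,6E)-8,8-dimethoxy-2,6-dimethyl-3-oxooct-6-en-5-yl acetate | COC(OC)/C=C(\C)[C@@H](OC(C)=O)CC(=O)C(C)C | intermediate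
7 | (2E,4S)-4-acetoxy-3,7-dimethyl-6-oxooct-2-enal | O=C/C=C(\C)[C@@H](OC(C)=O)CC(=O)C(C)C | intermediate
8 | 1-(triphenyl-λ5-phosphanylidene)propan-2-one | CC(=O)C=P(c1ccccc1)(c1ccccc1)c1ccccc1 | starting material
9 | (3E,5E,7S)-7-acetoxy-6,10-dimethylundeca-3,5-diene-2,9-dione | CC(=O)/C=C/C=C(\C)[C@@H](OC(C)=O)CC(=O)C(C)C | intermediate
10 | (4R,5E,7S)-7-acetoxy-4-[dimethyl(phenyl)silyl]-6,10-dimethylundec-5-ene-2,9-dione | CC(=O)C[C@@H]([Si](C)(C)c1ccccc1)/C=C(\C)[C@@H](OC(C)=O)CC(=O)C(C)C | intermediate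
11 | ethynylmagnesium bromide | C#C[Mg]Br | starting material
12 | bromomagnesium alkoxide of the C3 propargylic alcohol (C3 epimers) | C#CC(C)(O[Mg]Br)C[C@@H]([Si](C)(C)c1ccccc1)/C=C(\C)[C@@H](OC(C)=O)CC(=O)C(C)C | intermediate
13 | (5R,6E,8S)-8-acetoxy-5-[dimethyl(phenyl)silyl]-3,7,11-trimethyl-10-oxododec-6-en-1-yn-3-yl benzoate (C3 epimers) | C#CC(C)(OC(=O)c1ccccc1)C[C@@H]([Si](C)(C)c1ccccc1)/C=C(\C)[C@@H](OC(C)=O)CC(=O)C(C)C | intermediate
14 | (5R,6E,8S)-8-acetoxy-5-[dimethyl(phenyl)silyl]-3,7,11-trimethyl-10-oxododeca-1,2,6-trien-1-yl benzoate | O=C(OC=C=C(C)C[C@@H]([Si](C)(C)c1ccccc1)/C=C(\C)[C@@H](OC(C)=O)CC(=O)C(C)C)c1ccccc1 | intermediate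
15 | (5R,6E,8S)-8-acetoxy-5-[dimethyl(phenyl)silyl]-3,7,11-trimethyl-10-oxododeca-2,6-diene-1,1-diyl dibenzoate (2E/2Z) | O=C(OC(OC(=O)c1ccccc1)C=C(C)C[C@@H]([Si](C)(C)c1ccccc1)/C=C(\C)[C@@H](OC(C)=O)CC(=O)C(C)C)c1ccccc1 | intermediate
16 | (1S,7R)-7-[(1S)-1-acetoxy-4-methyl-3-oxopentyl]-3,7-dimethylcyclohepta-2,5-dien-1-yl benzoate | C1C(C)=C[C@H](OC(=O)c2ccccc2)[C@@](C)([C@@H](OC(C)=O)CC(=O)C(C)C)C=C1 | intermediate
17 | dioxirane of 16 at the side-chain ketone carbon | C1C(C)=C[C@H](OC(=O)c2ccccc2)[C@@](C)([C@@H](OC(C)=O)CC2(OO2)C(C)C)C=C1 | intermediate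
18 | 5α,6α-epoxide of 16 (1S,5S,6R,7R,8S, farnesane numbering) | C1C(C)=C[C@H](OC(=O)c2ccccc2)[C@@](C)([C@@H](OC(C)=O)CC(=O)C(C)C)[C@H]2O[C@H]21 | intermediate
19 | (1R,2S,4R,5S,6S,10S)-2-acetoxy-10-benzoyloxydauc-8-ene-4,6-diol | O[C@H]1CC(C)=C[C@H](OC(=O)c2ccccc2)[C@@]2(C)[C@@H](OC(C)=O)C[C@@](O)(C(C)C)[C@H]12 | intermediate
20 | angelic acid, (Z)-2-methylbut-2-enoic acid | C/C=C(/C)C(=O)O | starting material
21 | 2α-acetoxy-6α-angeloyloxy-10β-benzoyloxydauc-8-en-4β-ol (1R,2S,4R,5S,6S,10S) | C/C=C(/C)C(=O)O[C@H]1CC(C)=C[C@H](OC(=O)c2ccccc2)[C@@]2(C)[C@@H](OC(C)=O)C[C@@](O)(C(C)C)[C@H]12 | target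

## Step count and risks

Total step count: 10. Longest linear sequence: 10 (1 or 2 → 21).

**Step 7 (ring B closure).**
- Failure modes: Lewis-acid 1,4-elimination of the C5 silyl and C8 acetoxy groups to a diene, protodesilylation, or sluggish acylal formation.
- Fallback: it sets out from 13 and comes back at 16, and it activates a neutral aldehyde instead of generating a cation by ionisation. AgNTf2 in wet acetone takes 13 through the hydrolytic Saucy–Marbet sequence to the neral-type aldehyde (5R,6E,8S)-8-acetoxy-5-[dimethyl(phenyl)silyl]-3,7,11-trimethyl-10-oxododeca-2,6-dienal F1. Its 2E and 2Z forms are equilibrated with a trace of iodine.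
- Me2AlCl at −78 °C binds only the aldehyde oxygen, so the allylic acetate is not ionised. It promotes the intramolecular Hosomi–Sakurai closure of the 2Z form to the allylic alcohol (1S,7S)-7-[(1S)-1-acetoxy-4-methyl-3-oxopentyl]-3,7-dimethylcyclohepta-2,5-dien-1-ol F2. BzCl in pyridine then gives 16.

**Step 8 (directed epoxidation).**
- Failure modes: the hindered, unactivated ketone may form its dioxirane too slowly, so that intermolecular oxygen transfer to C2=C3 intrudes.
- Fallback: it sets out from 16 and comes back at 19, and it replaces the epoxide–radical logic by a sterically governed oxidation and a polar closure. A Wacker-type oxidation with divalent palladium (Pd(OAc)2, benzoquinone, aq HBF4, MeCN/DMA) touches only the disubstituted olefin. It puts the carbonyl on C5, distal to the quaternary carbon and its two β-acyloxy groups, and gives the ring B ketone (1S,7R)-7-[(1S)-1-acetoxy-4-methyl-3-oxopentyl]-3,7-dimethyl-5-oxocyclohept-2-en-1-yl benzoate F3.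
- Pyrrolidinium acetate closes C6 onto C10 by intramolecular aldol addition to the ketol 2α-acetoxy-10β-benzoyloxy-4β-hydroxydauc-8-en-6-one F4. Evans–Saksena reduction with Me4NBH(OAc)3, directed by the 4β-hydroxyl, delivers 19.

**Step 9 (ring A closure).**
- Failure modes: epoxide opening toward the C5 radical, deoxygenation to the olefin, or cis fusion.
- Fallback: it sets out from 18 and comes back at 19, and it uses a regiospecific enolate in place of the radical. DMSO and TfOH, then iPr2NEt (Kornblum-type epoxide oxidation, with attack at the less hindered C5), give the α-ketol (1S,6R,7R)-7-[(1S)-1-acetoxy-4-methyl-3-oxopentyl]-6-hydroxy-3,7-dimethyl-5-oxocyclohept-2-en-1-yl benzoate F5.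
- SmI2 (divalent samarium) in THF/MeOH at −78 °C removes the α-hydroxyl. The samarium enolate, located only at C6, undergoes a chelated aldol addition to the isopropyl ketone to give the ketol F4. This is reduced with Me4NBH(OAc)3 to 19.

## Further compounds

F1 | step 7 | (5R,6E,8S)-8-acetoxy-5-[dimethyl(phenyl)silyl]-3,7,11-trimethyl-10-oxododeca-2,6-dienal (2E/2Z) | O=CC=C(C)C[C@@H]([Si](C)(C)c1ccccc1)/C=C(\C)[C@@H](OC(C)=O)CC(=O)C(C)C
F2 | step 7 | (1S,7S)-7-[(1S)-1-acetoxy-4-methyl-3-oxopentyl]-3,7-dimethylcyclohepta-2,5-dien-1-ol | C1C(C)=C[C@H](O)[C@@](C)([C@@H](OC(C)=O)CC(=O)C(C)C)C=C1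
F3 | step 8 | (1S,7R)-7-[(1S)-1-acetoxy-4-methyl-3-oxopentyl]-3,7-dimethyl-5-oxocyclohept-2-en-1-yl benzoate | O=C1CC(C)=C[C@H](OC(=O)c2ccccc2)[C@@](C)([C@@H](OC(C)=O)CC(=O)C(C)C)C1
F4 | step 8 | 2α-acetoxy-10β-benzoyloxy-4β-hydroxydauc-8-en-6-one | O=C1CC(C)=C[C@H](OC(=O)c2ccccc2)[C@@]2(C)[C@@H](OC(C)=O)C[C@@](O)(C(C)C)[C@H]12
F5 | step 9 | (1S,6R,7R)-7-[(1S)-1-acetoxy-4-methyl-3-oxopentyl]-6-hydroxy-3,7-dimethyl-5-oxocyclohept-2-en-1-yl benzoate | O=C1CC(C)=C[C@H](OC(=O)c2ccccc2)[C@@](C)([C@@H](OC(C)=O)CC(=O)C(C)C)[C@H]1O
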